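## Structural features

The target 14 is a single cyclohexene ring with no fused or bridged partner and one exocyclic carbon; with the ring numbered C1 (OAc), C2 (OH), C3 (OH), C4=C5 and C6 (OBz) and the arm C7H2OBz on C5, every ring carbon is either oxygenated or part of the alkene. The four stereocentres C6, C1, C2 and C3 form an unbroken row between the two alkene termini, with O1/O2 cis, O2/O3 trans and O1/O6 trans, and the absolute configuration is 1S,2S,3R,6S. Five oxygens are in three different states (benzoate on O6 and O7, acetate on O1, free hydroxyl on O2 and O3), so the real difficulty is telling the oxygens apart, above all O1 from its cis neighbour O2 and O6 from the other allylic oxygen O3. The esters are the fragile part, because base moves the acetyl group from O1 to O2 or a benzoyl group from O6 to a free O1. The allylic C–O bonds at C3, C6 and C7 can ionise or be displaced with allylic shift, and a twofold elimination would aromatise the ring. The key step rests first on the fact that C5 is the α-carbon of an acrylate-type unit (C4=C5–C7) bonded to the carbinol carbon C6, which is the retron of a Morita–Baylis–Hillman adduct. It rests second on the fact that C3–C2–C1 has the configuration of C2–C3–C4 of D-arabinose, so only the ring bond C5–C6 and the stereocentre C6 have to be made.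

## Logic of the disconnections

14 ⇒ 12. The O1–acetyl bond is cut last. An acetate next to a free cis hydroxyl is the most migration-prone group of 14 and should not be carried through other steps. This leaves 12, in which O1, O2 and O3 are free and both benzoates are in place. The forward step must acylate O1 only; it does so through the cyclic intermediate 13, whose opening is governed by the ring conformation.

12 ⇒ 11. The three O–H bonds are traced back to one acetal across O1/O2 and one silyl ether on O3. Both are acid-labile, so one operation frees all three hydroxyls and no base is needed once the benzoates are present. The forward step must neither cleave nor move a benzoate.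

11 ⇒ 10. Both benzoyl C–O bonds (O6 and O7) are cut together. In 10 exactly these two hydroxyls are free, so one exhaustive acylation suffices and O6 never has to be distinguished from O3. The forward step must acylate a hindered secondary allylic hydroxyl with retention.

10 ⇒ 9. The C7 alcohol is traced to the thioester oxidation level. This restores the activated alkene that the ring closure needs. The forward step must deliver hydride to the carbonyl carbon only, not to C4.

9 ⇒ 8. The ring bond C5–C6 is cut. This opens the only ring and removes the only stereocentre that the chiral pool does not supply, leaving an acyclic chain with three stereocentres. The forward step needs face selectivity at the aldehyde and must prefer cyclisation to oligomerisation without disturbing C1.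

8 ⇒ 6. The C6 aldehyde is traced to a primary silyl ether carrying the same silyl group as O3. The aldehyde is delicate and should be made immediately before use, and identical silyl groups cost only one step to install. The forward step must convert the primary silyl ether only; it passes through 7.

6 ⇒ 5. The two Si–O bonds are cut. The forward step must cap both hydroxyls without triggering conjugate addition of O6–H to C4.

5 ⇒ 3 + 4. The C4=C5 double bond is cut. The seven-carbon chain divides into 3 (five carbons, all three stereocentres) and 4 (C5, C7 and the sulfur). The forward step is an olefination of a lactol carrying two free hydroxyls; alkene geometry is not critical because step 5 erases it.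

3 ⇒ 1 + 2. The two acetal C–O bonds are cut. The acetal blocks O1/O2 on the only cis-diol of the pyranose form and leaves the anomeric hydroxyl free for olefination. The forward step must stop at the monoacetal.

## Other disconnections considered

Alternative 1: The ring is cut at C2–C3 and C1–C6. This separates a two-carbon cis-dioxygenated unit (C1, C2) from a four-carbon unit that already carries C7 at the ester level. Forward, methyl coumalate A1 and 2,2-dimethyl-1,3-dioxole A2 would combine in an inverse-electron-demand [4+2] cycloaddition. In the same operation a cycloreversion would expel the lactone bridge as gas and leave the cyclohexadiene ester A3.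
- In its favour: two ring bonds and the carbocycle arise in one operation from two small achiral partners. The electron-poor pyrone A1 and the electron-rich enol ether A2 are well matched, A2 is symmetric so no regiochemical question arises, and the ring of A2 guarantees the cis relation of O1 and O2.
- Better than the chosen plan: ring construction takes one step against five to reach 9, and the concerted mechanism is at least as predictable as a nucleophile-catalysed aldol closure.
- Against it: A3 is chiral only through the position of the ester relative to the diol, and nothing in A1 or A2 fixes that. A chiral catalyst or a resolution would have to supply what 1 supplies at no cost.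
- Against it: A3 is one elimination away from an aromatic ring at the temperature the cycloreversion needs.
- Against it: A3 still lacks O3 and O6. They would have to be added anti to the acetonide, for instance through the peroxide A9 of Alternative 3, and then told apart. In the chosen plan O3 comes protected from 1 and O6 appears alone and free in 9.
- Step economy: after oxygenation, differentiation, reduction and acylation the sequence should be about as long as the chosen one.

Alternative 2: The cut runs through C3–C4 and C5–C6. The diene A4, (1E,3E)-1,4-diacetoxybuta-1,3-diene, carries C6, C1, C2 and C3 together with O6 and O3. The dienophile A5, 2-bromoacrolein, carries C5, C4 and C7. The forward step would be the catalytic asymmetric Diels–Alder reaction of A4 with A5 under the chiral catalyst A6, an N-tosyl B-butyl oxazaborolidinone made from tryptophan. It would give the endo-formyl adduct A7.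
- In its favour: the whole carbon skeleton including C7 is assembled in one step, and the absolute configuration comes from the catalyst A6 and not from a stoichiometric chiral starting material.
- In its favour: the E,E geometry of A4 translates suprafacially into cis O3/O6, as 14 requires. The bromine of A5 is a built-in leaving group for later formation of C4=C5. The remaining C1=C2 alkene of A7 could be cis-dihydroxylated anti to both flanking acyloxy groups to set O1 and O2.
- Equal or better than the chosen plan: the relative configuration at C6 follows from orbital-symmetry rules and not from a conformational preference.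
- Against it: A4 is a hindered, weakly donating diene, whereas catalysts of the type of A6 are established for more reactive dienes, so rate and enantioselectivity with A5 are open.
- Against it: after dehydrobromination of A7 the ring holds a skipped diene with two allylic esters and can aromatise by elimination, which dictates the order of steps.
- Against it, most seriously: O3 and O6 arrive in A7 with identical acyl groups although 14 needs a benzoate on O6 and a free hydroxyl on O3, and O1/O2 would again emerge as an undifferentiated cis-diol. The chosen plan differentiates O6, O3 and the O1/O2 pair by construction.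
- Step economy: the skeleton costs one step instead of five, but dihydroxylation, elimination, reduction and a series of acyl exchanges follow, so the total is expected to be equal or higher.

Alternative 3: No carbon–carbon bond is cut; the C3–O and C6–O bonds are disconnected together. This leads back to the diene ester A3, here taken from (−)-shikimic acid A8 by esterification, acetonide formation on its cis-diol and dehydration of the remaining hydroxyl. Forward, singlet oxygen would add [4+2] across C3 and C6 of A3 on the face opposite the acetonide to give the endoperoxide A9.
- In its favour: all seven carbons, the ring and the stereocentres C1 and C2 come from the chiral pool compound A8.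
- Better than the chosen plan: C3 and C6 are both set in one concerted suprafacial step with one face blocked by the cis-fused dioxolane, which is probably more reliable than the face selectivity at C6 in the chosen key step.
- Equal: A9 should be reached in about four to five steps from A8, against five steps to 9.
- Against it: A9 delivers O3 and O6 as the two ends of one peroxide bridge, while 14 needs them different. Reductive cleavage would expose two allylic secondary hydroxyls of similar reactivity. A base-induced Kornblum–DeLaMare rearrangement would break the symmetry only at the price of a ketone that must be reduced again stereoselectively.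
- Against it: A3 is electron-poor towards the electrophilic oxidant, can undergo ene reaction at C1–H or C2–H, and aromatises easily. A peroxide also has to be handled on scale.
- Comparison: the pericyclic step is mechanistically the cleaner one. The chosen plan is safer on differentiating the oxygens, because O6 is formed as the only free hydroxyl and O3 is already masked. The step counts should be about equal.

Key step: step 5

Remarks on the chemistry

- The labels of 14 (ring C1–C6, exocyclic C7; O1, O2, O3, O6, O7) are used for the same atoms in every intermediate, open-chain ones included.
- A cross-check of configurations confirms that C1, C2 and C3 of 8 and 9 have the spatial arrangement of C4, C3 and C2 of 1 and of the same centres in 14, and that 9 has O6 trans to O1 as in 14. The skeletons of the key-step precursor and product therefore need no change.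
- Precursor design: the silyl group on O3 (and temporarily on O6) is triethylsilyl instead of a bulkier tert-butyldimethylsilyl group. A primary triethylsilyl ether can be oxidised directly under Swern conditions, which saves a separate deprotection. The O3 triethylsilyl ether is also cleaved by the same mild acid that opens the acetonide.
- The thioester is reduced with i-Bu2AlH and not with a borohydride, to exclude conjugate reduction.
- Assumption: 4 is used as the purchased, salt-free ylide.
- 3 is an anomeric mixture and 13 a mixture at the orthoester carbon; these centres are left undefined because both disappear in the next transformation.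

## Route

Step 1
Reactants: 1 D-arabinose; 2 2,2-dimethoxypropane
Product: 3 3,4-O-isopropylidene-D-arabinopyranose (anomeric mixture)
Conditions: 2 (2 equiv), p-TsOH·H2O (cat.), DMF, rt; Et3N quench
Reagents that add atoms: none
Why: Acid-catalysed transacetalisation under kinetic control; the cis-vicinal pair at sugar positions 3 and 4 (O2 and O1 in target labels) closes a five-membered dioxolane while the anomeric hydroxyl stays free, and limiting 2 avoids the diacetal. No stereocentre is touched.

Step 2
Reactants: 3 3,4-O-isopropylidene-D-arabinopyranose; 4 S-ethyl (triphenylphosphoranylidene)thioacetate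
Product: 5 S-ethyl (2E,4R,5S,6R)-4,7-dihydroxy-5,6-(isopropylidenedioxy)hept-2-enethioate
Conditions: 4 (1.4 equiv), PhCO2H (0.1 equiv), CH2Cl2, 40 °C
Reagents that add atoms: none
Why: Wittig olefination of the open-chain aldehyde tautomer of the lactol by a stabilised acyl ylide; catalytic benzoic acid speeds ring opening, and the reversible addition of a stabilised ylide favours the E-alkene. The three stereocentres are not involved.

Step 3
Reactants: 5 S-ethyl (2E,4R,5S,6R)-4,7-dihydroxy-5,6-(isopropylidenedioxy)hept-2-enethioate
Product: 6 S-ethyl (2E,4R,5R,6R)-5,6-(isopropylidenedioxy)-4,7-bis(triethylsilyloxy)hept-2-enethioate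
Conditions: Et3SiOTf (2.4 equiv), 2,6-lutidine (4 equiv), CH2Cl2, −78 °C
Reagents that add atoms: triethylsilyl trifluoromethanesulfonate, CC[Si](CC)(CC)OS(=O)(=O)C(F)(F)F
Why: Silylation of both hydroxyls by a silyl triflate and a hindered non-nucleophilic base; the low temperature and the absence of a nucleophilic base prevent oxa-Michael addition of O6–H to C4 and acyl transfer at the thioester.

Step 4
Reactants: 6 S-ethyl (2E,4R,5R,6R)-5,6-(isopropylidenedioxy)-4,7-bis(triethylsilyloxy)hept-2-enethioate
Product: 8 S-ethyl (2E,4R,5R,6S)-5,6-(isopropylidenedioxy)-7-oxo-4-(triethylsilyloxy)hept-2-enethioate, via alkoxydimethylsulfonium chloride 7 (not isolated)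
Conditions: (COCl)2 (4 equiv), DMSO (8 equiv), CH2Cl2, −78 to −40 °C; then Et3N (12 equiv), −78 to 0 °C
Reagents that add atoms: none
Why: Swern oxidation applied directly to the silyl ether: chlorodimethylsulfonium chloride attacks the unhindered primary Si–O oxygen, the silyl group leaves as Et3SiCl, and the alkoxysulfonium salt 7 collapses to the aldehyde when Et3N is added. The hindered secondary allylic silyl ether on O3 should be inert at this temperature, and C1 should keep its configuration if the mixture stays cold and 8 is used at once.

Step 5
Reactants: 8 S-ethyl (2E,4R,5R,6S)-5,6-(isopropylidenedioxy)-7-oxo-4-(triethylsilyloxy)hept-2-enethioate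
Product: 9 S-ethyl (3R,4R,5R,6S)-6-hydroxy-4,5-(isopropylidenedioxy)-3-(triethylsilyloxy)cyclohex-1-ene-1-carbothioate
Conditions: PMe3 (0.3 equiv, 1.0 M in THF), CH2Cl2 (0.05 M), rt, Ar
Reagents that add atoms: none
Why: PMe3 adds in conjugate fashion to C4 of the thioenoate to give a β-phosphonium thioester enolate; its α-carbon C5 adds to the tethered aldehyde carbon C6, a proton moves from C5 to the new alkoxide, and E1cB loss of PMe3 from C4 restores the C4=C5 alkene inside the new ring and returns the catalyst. The closest known reaction type is the trialkylphosphine-catalysed intramolecular Morita–Baylis–Hillman cyclisation of enoate, enone and thioenoate aldehydes to cyclohexenols. The six-membered ring closes in the 6-exo-trig mode at the aldehyde carbonyl, with the enolate double bond C5=C7 outside the ring (enolexo). The one new stereocentre, C6, is controlled by the neighbouring stereocentre C1: in the chair-like transition state the carbonyl oxygen should lie pseudoaxial and antiperiplanar to the C1–O1 bond, which opposes the C=O and C–O dipoles and avoids allylic 1,2-strain against the thioester on C5, so the alkoxide ends up trans to O1 (6S). The step needs conjugate addition of the phosphine in preference to attack at the aldehyde, cyclisation in preference to oligomerisation, and no epimerisation at C1 or β-elimination of O2; the soft and weakly basic phosphine, the high acceptor strength of the thioenoate, dilution, and the cis-dioxolane that holds C6 and C3 gauche about C1–C2 should secure this. Any Z-thioenoate carried along converges on the same product because the alkene geometry is lost in the phosphonium enolate.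

Step 6
Reactants: 9 S-ethyl (3R,4R,5R,6S)-6-hydroxy-4,5-(isopropylidenedioxy)-3-(triethylsilyloxy)cyclohex-1-ene-1-carbothioate
Product: 10 (1S,4R,5R,6R)-2-(hydroxymethyl)-5,6-(isopropylidenedioxy)-4-(triethylsilyloxy)cyclohex-2-en-1-ol
Conditions: i-Bu2AlH (4 equiv), CH2Cl2, −78 to −20 °C; aq. KNaC4H4O6
Reagents that add atoms: none
Why: Hydride 1,2-reduction: the thioester passes through the hemithioacetal aluminate and the enal to the allylic alcohol, because the aluminium hydride adds at the carbonyl carbon and not at C4. The silyl ether, the acetonide and all stereocentres should be inert at low temperature.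

Step 7
Reactants: 10 (1S,4R,5R,6R)-2-(hydroxymethyl)-5,6-(isopropylidenedioxy)-4-(triethylsilyloxy)cyclohex-2-en-1-ol
Product: 11 [(3R,4R,5R,6S)-6-(benzoyloxy)-4,5-(isopropylidenedioxy)-3-(triethylsilyloxy)cyclohex-1-en-1-yl]methyl benzoate
Conditions: BzCl (3 equiv), pyridine, DMAP (0.1 equiv), CH2Cl2, 0 °C to rt
Reagents that add atoms: benzoyl chloride, O=C(Cl)c1ccccc1
Why: DMAP-catalysed acylation of the only two free hydroxyls (O6–H and O7–H), so no selectivity is required. C6 keeps its configuration because the C6–O bond is not broken.

Step 8
Reactants: 11 [(3R,4R,5R,6S)-6-(benzoyloxy)-4,5-(isopropylidenedioxy)-3-(triethylsilyloxy)cyclohex-1-en-1-yl]methyl benzoate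
Product: 12 [(3R,4S,5S,6S)-6-(benzoyloxy)-3,4,5-trihydroxycyclohex-1-en-1-yl]methyl benzoate
Conditions: TFA/H2O (4:1), 0 °C to rt; toluene co-evaporation
Reagents that add atoms: none
Why: Acid hydrolysis removes the isopropylidene acetal and the triethylsilyl ether in one operation. Acid is chosen because ester migration runs through alkoxide attack, and the O6 benzoate and O1–H are trans-diaxial in the preferred half-chair, which cannot close the five-membered orthoacid that migration requires.

Step 9
Reactants: 12 [(3R,4S,5S,6S)-6-(benzoyloxy)-3,4,5-trihydroxycyclohex-1-en-1-yl]methyl benzoate
Product: 14 [(3R,4S,5S,6S)-5-acetoxy-6-(benzoyloxy)-3,4-dihydroxycyclohex-1-en-1-yl]methyl benzoate, via cyclic O1/O2 methyl orthoacetate 13 (not isolated)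
Conditions: MeC(OMe)3 (1.5 equiv), CSA (0.05 equiv), CH2Cl2, rt; then AcOH/H2O (4:1), rt
Reagents that add atoms: trimethyl orthoacetate, COC(C)(OC)OC; water, O
Why: Acid-catalysed orthoester exchange closes the five-membered cyclic orthoacetate 13 on the cis pair O1/O2 in preference to the trans pair O2/O3, and mild aqueous acid opens the derived 2-hydroxy-1,3-dioxolane under stereoelectronic control to the axial acetate and the equatorial hydroxyl (orthoester method for monoacylation of cis-diols). In the favoured half-chair the C6 benzoate is pseudoaxial to avoid allylic 1,2-strain against the C7 arm, which makes O1 axial and O2 equatorial, so the acetyl group should end on O1.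

## Compound list

1 | D-arabinose | O[C@H](CO)[C@@H](O)[C@H](O)C=O | starting material
2 | 2,2-dimethoxypropane | COC(C)(C)OC | starting material
3 | 3,4-O-isopropylidene-D-arabinopyranose (anomeric mixture) | CC1(C)O[C@@H]2COC(O)[C@@H](O)[C@@H]2O1 | intermediate
4 | S-ethyl (triphenylphosphoranylidene)thioacetate | CCSC(=O)C=P(c1ccccc1)(c1ccccc1)c1ccccc1 | starting material
5 | S-ethyl (2E,4R,5S,6R)-4,7-dihydroxy-5,6-(isopropylidenedioxy)hept-2-enethioate | CC1(C)O[C@H](CO)[C@@H](O1)[C@H](O)/C=C/C(=O)SCC | intermediate
6 | S-ethyl (2E,4R,5R,6R)-5,6-(isopropylidenedioxy)-4,7-bis(triethylsilyloxy)hept-2-enethioate | CC1(C)O[C@H](CO[Si](CC)(CC)CC)[C@@H](O1)[C@H](O[Si](CC)(CC)CC)/C=C/C(=O)SCC | intermediate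
7 | alkoxydimethylsulfonium chloride on O6 of the chain (O3 triethylsilyl ether and acetonide retained) | CC1(C)O[C@H](CO[S+](C)C)[C@@H](O1)[C@H](O[Si](CC)(CC)CC)/C=C/C(=O)SCC.[Cl-] | intermediate
8 | S-ethyl (2E,4R,5R,6S)-5,6-(isopropylidenedioxy)-7-oxo-4-(triethylsilyloxy)hept-2-enethioate | CC1(C)O[C@H](C=O)[C@@H](O1)[C@H](O[Si](CC)(CC)CC)/C=C/C(=O)SCC | intermediate
9 | S-ethyl (3R,4R,5R,6S)-6-hydroxy-4,5-(isopropylidenedioxy)-3-(triethylsilyloxy)cyclohex-1-ene-1-carbothioate (target labels: O1/O2 acetonide, O3 silyl ether, O6–H free and trans to O1) | CC1(C)O[C@H]2[C@@H](O1)[C@H](O[Si](CC)(CC)CC)C=C(C(=O)SCC)[C@@H]2O | intermediate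
10 | (1S,4R,5R,6R)-2-(hydroxymethyl)-5,6-(isopropylidenedioxy)-4-(triethylsilyloxy)cyclohex-2-en-1-ol (target labels: O6–H and O7–H free) | CC1(C)O[C@H]2[C@@H](O1)[C@H](O[Si](CC)(CC)CC)C=C(CO)[C@@H]2O | intermediate
11 | [(3R,4R,5R,6S)-6-(benzoyloxy)-4,5-(isopropylidenedioxy)-3-(triethylsilyloxy)cyclohex-1-en-1-yl]methyl benzoate (O6,O7-dibenzoate of 10) | CC1(C)O[C@H]2[C@@H](O1)[C@H](O[Si](CC)(CC)CC)C=C(COC(=O)c1ccccc1)[C@@H]2OC(=O)c1ccccc1 | intermediate
12 | [(3R,4S,5S,6S)-6-(benzoyloxy)-3,4,5-trihydroxycyclohex-1-en-1-yl]methyl benzoate | O[C@H]1[C@@H](O)[C@H](O)C=C(COC(=O)c2ccccc2)[C@@H]1OC(=O)c1ccccc1 | intermediate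
13 | cyclic O1/O2 methyl orthoacetate (1-methoxyethylidene acetal) of 12, O3–H free | COC1(C)O[C@H]2[C@@H](O1)[C@H](O)C=C(COC(=O)c1ccccc1)[C@@H]2OC(=O)c1ccccc1 | intermediate
14 | [(3R,4S,5S,6S)-5-acetoxy-6-(benzoyloxy)-3,4-dihydroxycyclohex-1-en-1-yl]methyl benzoate (1S,2S,3R,6S in target labels) | CC(=O)O[C@H]1[C@@H](O)[C@H](O)C=C(COC(=O)c2ccccc2)[C@@H]1OC(=O)c1ccccc1 | target

## Step count and least certain steps

Total step count: 9. Longest linear sequence: 9 steps (1 to 14; the route is fully linear).

Step 5 (key step). The most likely problem is poor facial selectivity in the aldol addition at C6. The control rests on a single α-alkoxy centre and the addition is reversible before the proton transfer. Slow turnover would also give time for epimerisation at C1. Fallback, setting out from 8 and returning at 11: the wrong sense of cyclisation is accepted and corrected later by substitution with inversion. The C6-epimeric cyclohexenyl thioester F1 would be reduced with i-Bu2AlH as in step 6 to the C6-epimeric diol F2. The primary O7–H would be benzoylated selectively (BzCl 1.05 equiv, 2,4,6-collidine, CH2Cl2, −40 °C) to the C6-epimeric O7-monobenzoate F3. A Mitsunobu reaction on F3 (PPh3, DIAD, PhCO2H, toluene, 0 °C to rt) would install the O6 benzoate with inversion, entering anti to the dioxolane, and give 11.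

Step 9. The most likely problem is acetylation of the wrong oxygen of the cis pair (O2 instead of O1) if the ring populates the other half-chair, or acetyl migration from O1 to O2 during work-up. The selectivity rests on a conformational preference and not on a covalent device. Fallback, setting out from 12 and returning at 14: the trans-diequatorial pair O2/O3 is tied up selectively as the O2,O3-butane-2,3-diacetal F4 (2,2,3,3-tetramethoxybutane, CH(OMe)3, CSA cat., MeOH, 50 °C). This acetal type takes trans-diequatorial diols in preference to cis-diols. The only free hydroxyl is then acetylated (Ac2O, pyridine, DMAP, 0 °C) to the O1-acetate F5, and TFA/H2O (9:1) at 0 °C removes the diacetal to give 14.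

Step 4. The most likely problem is incomplete conversion of the primary silyl ether or partial loss of the secondary silyl ether on O3, since both silyl groups are the same and the discrimination is purely steric. Fallback, setting out from 6 and returning at 8: deprotection and oxidation are separated. HF·pyridine buffered with pyridine in THF at 0 °C removes the primary silyl group to give the O3-silylated primary alcohol F6, which is oxidised with Dess–Martin periodinane and NaHCO3 in CH2Cl2 to 8.

Step 2. The most likely problem is conjugate addition of the primary O6–H to C4 of the new thioenoate (six-membered oxa-Michael closure), or lactonisation of any Z-isomer onto O3–H with loss of the thiol. Both follow from carrying free hydroxyls next to a strong acceptor. Fallback, setting out from 3 and returning at 6: the acceptor is introduced only after the hydroxyls are capped. Wittig methylenation of 3 (Ph3PCH3Br, KOt-Bu, THF, 0 °C to rt) gives the terminal alkene diol F7, and silylation as in step 3 gives its bis(triethylsilyl) ether F8. Cross-metathesis of F8 with S-ethyl thioacrylate in CH2Cl2 at 40 °C then gives 6 as the E-isomer. The catalyst is the second-generation Hoveyda–Grubbs catalyst, [1,3-bis(2,4,6-trimethylphenyl)imidazolidin-2-ylidene]dichloro(2-isopropoxybenzylidene)ruthenium.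

## Further compounds

F1 | step 5 | C6-epimer of 9 (O6 cis to O1) | CC1(C)O[C@H]2[C@@H](O1)[C@H](O[Si](CC)(CC)CC)C=C(C(=O)SCC)[C@H]2O
F2 | step 5 | C6-epimer of 10 | CC1(C)O[C@H]2[C@@H](O1)[C@H](O[Si](CC)(CC)CC)C=C(CO)[C@H]2O
F3 | step 5 | O7-monobenzoate of F2 (O6–H free, cis to O1) | CC1(C)O[C@H]2[C@@H](O1)[C@H](O[Si](CC)(CC)CC)C=C(COC(=O)c1ccccc1)[C@H]2O
F4 | step 9 | O2,O3-butane-2,3-diacetal of 12 (O1–H free; both acetal carbons S, methoxy groups axial) | O[C@H]1[C@H]2O[C@](C)(OC)[C@@](C)(OC)O[C@@H]2C=C(COC(=O)c2ccccc2)[C@@H]1OC(=O)c1ccccc1
F5 | step 9 | O1-acetate of F4 | CC(=O)O[C@H]1[C@H]2O[C@](C)(OC)[C@@](C)(OC)O[C@@H]2C=C(COC(=O)c2ccccc2)[C@@H]1OC(=O)c1ccccc1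
F6 | step 4 | O3-triethylsilyl ether of 5 (primary O6–H free) | CC1(C)O[C@H](CO)[C@@H](O1)[C@H](O[Si](CC)(CC)CC)/C=C/C(=O)SCC
F7 | step 2 | 1,2-dideoxy-4,5-O-isopropylidene-D-arabino-hex-1-enitol | CC1(C)O[C@H](CO)[C@@H](O1)[C@H](O)C=C
F8 | step 2 | 3,6-bis-O-(triethylsilyl) ether of F7 | CC1(C)O[C@H](CO[Si](CC)(CC)CC)[C@@H](O1)[C@H](O[Si](CC)(CC)CC)C=C
A1 | alternative 1 | methyl coumalate (methyl 2-oxo-2H-pyran-5-carboxylate) | COC(=O)C1=COC(=O)C=C1
A2 | alternative 1 | 2,2-dimethyl-1,3-dioxole | CC1(C)OC=CO1
A3 | alternative 1 | methyl (3R,4S)-3,4-(isopropylidenedioxy)cyclohexa-1,5-diene-1-carboxylate | CC1(C)O[C@H]2[C@@H](O1)C=CC(C(=O)OC)=C2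
A4 | alternative 2 | (1E,3E)-1,4-diacetoxybuta-1,3-diene | CC(=O)O/C=C/C=C/OC(C)=O
A5 | alternative 2 | 2-bromoacrolein | C=C(Br)C=O
A6 | alternative 2 | (4S)-2-butyl-4-(1H-indol-3-ylmethyl)-3-tosyl-1,3,2-oxazaborolidin-5-one | CCCCB1OC(=O)[C@H](Cc2c[nH]c3ccccc23)N1S(=O)(=O)c1ccc(C)cc1
A7 | alternative 2 | 2,5-diacetoxy-1-bromocyclohex-3-ene-1-carbaldehyde (endo-formyl adduct) | C1=C[C@H](OC(C)=O)C[C@](Br)(C=O)[C@@H]1OC(C)=O
A8 | alternative 3 | (−)-shikimic acid | C1[C@H]([C@@H]([C@@H](C=C1C(=O)O)O)O)O
A9 | alternative 3 | bicyclic endoperoxide methyl ester (peroxide bridging C3 and C6, acetonide on O1/O2) | CC1(C)O[C@H]2[C@@H](O1)[C@H]3C=C(C(=O)OC)[C@@H]2OO3
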